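A direct plan would couple 5-bromo-2-(3,5-dimethoxyphenoxy)-1,3-dimethoxybenzene A1 with 2,4,6-trimethoxyphenol A2 in a copper-catalysed Ullmann reaction to give the heptamethyl ether A3, would free the heptaphenol A4 with BBr3, and would brominate A4 once with NBS. Its weakest steps would be:
- the coupling that forms the ring B–O–ring C ether, because the electron-rich bromide A1 would have to react with the di-ortho-substituted phenol A2, which is easily oxidised to a quinone;
- the monobromination, because rings A, B and C of A4 would all be phloroglucinol-type nucleophiles, so that neither the ring attacked nor the number of bromine atoms would be controlled;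
- the halogenation that leads to A1, because ring A would be attacked before ring B.

**Strategy.** Ring C is read as a folded triketide: its ether carbon C1 lies between the oxygenated carbons C2 and C6, and the bromine on C5 between the oxygenated C4 and C6, the pattern of a 3-bromo-4-methoxy-2-pyrone with an aryloxymethyl group at position 6. The phenol of the ring A–ring B diaryl ether would be alkylated with a bromomethylpyrone, and methoxide would turn the pyrone into the benzene ring by ring opening and Claisen closure of the C1–C6 bond. One operation would create ring C with its hindered ether carbon, three further oxygens and the bromine in place, so neither a coupling at a di-ortho-substituted carbon nor a bromination of the assembled polyphenol is needed.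

Key step: step 6

Remark on the chemistry: the target has no stereocentre; 2,6-dimethoxyphenol, 1-iodo-3,5-dimethoxybenzene and 4-methoxy-6-methyl-2H-pyran-2-one are taken as purchasable.

Step 1
Reactants: 1 2,6-dimethoxyphenol; 2 1-iodo-3,5-dimethoxybenzene
Product: 3 2-(3,5-dimethoxyphenoxy)-1,3-dimethoxybenzene
Conditions: CuI (10 mol %), picolinic acid (20 mol %), K3PO4 (2 equiv), DMSO, 90 °C, argon
Reagents that add atoms: none
Why: Ullmann-type copper-catalysed C–O coupling in which the hindered partner is the electron-rich phenoxide and the halide is unhindered, the arrangement for which the picolinate ligand is suited.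

Step 2
Reactants: 3 2-(3,5-dimethoxyphenoxy)-1,3-dimethoxybenzene
Product: 5 4-(3,5-dimethoxyphenoxy)-3,5-dimethoxyphenol, via pinacol boronate 4 (not isolated)
Conditions: [Ir(OMe)(cod)]2 (1.5 mol %), 4,4'-di-tert-butyl-2,2'-bipyridine (3 mol %), B2pin2 (1.0 equiv), THF, 80 °C; then 2KHSO5·KHSO4·K2SO4 (aq.), acetone, rt
Reagents that add atoms: potassium peroxymonosulfate, [K+].OOS(=O)(=O)[O-]
Why: Iridium-catalysed C–H borylation is governed by sterics, so only the C–H bond of ring B para to the ether oxygen, the one C–H bond without an ortho substituent (every C–H bond of ring A lies between two oxygens), should be borylated, and the C–B bond is then oxidised to the phenol in the same flask (C–H borylation/oxidation).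

Step 3
Reactants: 6 4-methoxy-6-methyl-2H-pyran-2-one
Product: 7 3-bromo-4-methoxy-6-methyl-2H-pyran-2-one
Conditions: NBS (1.05 equiv), MeCN, rt, dark
Reagents that add atoms: N-bromosuccinimide, O=C1CCC(=O)N1Br
Why: Electrophilic bromination should take place at C3, the nucleophilic carbon of the vinylogous ester between the carbonyl group and the methoxy-bearing carbon, which is the usual site of halogenation of 4-alkoxy-2-pyrones.

Step 4
Reactants: 7 3-bromo-4-methoxy-6-methyl-2H-pyran-2-one
Product: 8 3-bromo-6-(bromomethyl)-4-methoxy-2H-pyran-2-one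
Conditions: NBS (1.1 equiv), AIBN (5 mol %), PhCF3, 85 °C
Reagents that add atoms: N-bromosuccinimide, O=C1CCC(=O)N1Br
Why: Wohl–Ziegler radical bromination should select the 6-methyl group, whose C–H bonds are the only allylic ones, C3 being already blocked against ionic bromination.

Step 5
Reactants: 5 4-(3,5-dimethoxyphenoxy)-3,5-dimethoxyphenol; 8 3-bromo-6-(bromomethyl)-4-methoxy-2H-pyran-2-one
Product: 9 3-bromo-6-{[4-(3,5-dimethoxyphenoxy)-3,5-dimethoxyphenoxy]methyl}-4-methoxy-2H-pyran-2-one
Conditions: K2CO3 (1.5 equiv), acetone, rt to 40 °C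
Reagents that add atoms: none
Why: Williamson ether synthesis, the SN2 attack of the phenoxide on the primary allylic bromide being faster than conjugate addition to the pyrone, whose vinylic bromine is not displaced.

Step 6
Reactants: 9 3-bromo-6-{[4-(3,5-dimethoxyphenoxy)-3,5-dimethoxyphenoxy]methyl}-4-methoxy-2H-pyran-2-one
Product: 12 4-bromo-2-[4-(3,5-dimethoxyphenoxy)-3,5-dimethoxyphenoxy]-5-methoxybenzene-1,3-diol, via keto ester 10 (not isolated), via cyclohexenedione 11 (not isolated)
Conditions: NaOMe (4 equiv), MeOH, 65–100 °C (sealed tube), argon; then 1 M HCl, 0 °C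
Reagents that add atoms: none
Why: Proposed new method: methoxide should add to the lactone carbonyl of 9 and open the ring to keto ester 10, in which the ester carbon and the methylene next to the ketone remain cis on the tetrasubstituted double bond as they were in the pyrone; the OCH2 group, acidified by the ketone and the aryloxy oxygen, should then give an enolate whose carbon attacks the ester (intramolecular Claisen condensation), and loss of methoxide should give enedione 11, which enolises to the phenoxide of 12. The closest known reaction type is the biomimetic polyketide Claisen cyclisation, in which alkoxides open 4-oxygenated 2-pyrones that carry a 6-(2-oxoalkyl) chain and the keto esters so formed close to acylphloroglucinols; new is the use of an aryloxymethyl ketone as the carbon nucleophile and of a brominated vinylogous carbonate as the acyl donor. Ring C is closed by a 6-(enolendo)-exo-trig attack that forms the C1–C6 bond, C1 being the former OCH2 carbon and C6 the former lactone carbonyl carbon. No stereocentre remains, because the sp3 ring carbons of 11 are lost on aromatisation. The step needs carbon acylation to win over the reversible oxygen acylation that returns the pyrone and over retro-Claisen cleavage of the ketone by methoxide, which is secured because only the C–C closure ends in an aromatic phenoxide and is therefore irreversible. The place of the bromine on C5, between the C4 methoxy group and the C6 hydroxyl, is fixed by the pyrone, since the vinylic C–Br bond is inert to methoxide.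

Step 7
Reactants: 12 4-bromo-2-[4-(3,5-dimethoxyphenoxy)-3,5-dimethoxyphenoxy]-5-methoxybenzene-1,3-diol
Product: 13 2-bromo-4-[4-(3,5-dihydroxyphenoxy)-3,5-dihydroxyphenoxy]benzene-1,3,5-triol
Conditions: BBr3 (10 equiv), CH2Cl2, −78 °C to rt; then MeOH, H2O, 0 °C
Reagents that add atoms: none
Why: Lewis acid-mediated cleavage of aryl methyl ethers with excess BBr3 should remove the five methyl groups while the diaryl ether bonds and the aryl bromide stay intact.

Compound list
1 | 2,6-dimethoxyphenol | COc1cccc(OC)c1O | starting material
2 | 1-iodo-3,5-dimethoxybenzene | COc1cc(I)cc(OC)c1 | starting material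
3 | 2-(3,5-dimethoxyphenoxy)-1,3-dimethoxybenzene | COc1cc(OC)cc(Oc2c(OC)cccc2OC)c1 | intermediate
4 | 2-[4-(3,5-dimethoxyphenoxy)-3,5-dimethoxyphenyl]-4,4,5,5-tetramethyl-1,3,2-dioxaborolane | COc1cc(OC)cc(Oc2c(OC)cc(B3OC(C)(C)C(C)(C)O3)cc2OC)c1 | intermediate
5 | 4-(3,5-dimethoxyphenoxy)-3,5-dimethoxyphenol | COc1cc(OC)cc(Oc2c(OC)cc(O)cc2OC)c1 | intermediate
6 | 4-methoxy-6-methyl-2H-pyran-2-one | COC1=CC(=O)OC(C)=C1 | starting material
7 | 3-bromo-4-methoxy-6-methyl-2H-pyran-2-one | COC1=C(Br)C(=O)OC(C)=C1 | intermediate
8 | 3-bromo-6-(bromomethyl)-4-methoxy-2H-pyran-2-one | COC1=C(Br)C(=O)OC(CBr)=C1 | intermediate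
9 | 3-bromo-6-{[4-(3,5-dimethoxyphenoxy)-3,5-dimethoxyphenoxy]methyl}-4-methoxy-2H-pyran-2-one | COC1=C(Br)C(=O)OC(COc2cc(OC)c(Oc3cc(OC)cc(OC)c3)c(OC)c2)=C1 | intermediate
10 | methyl (2Z)-2-bromo-6-[4-(3,5-dimethoxyphenoxy)-3,5-dimethoxyphenoxy]-3-methoxy-5-oxohex-2-enoate | COC(=O)/C(Br)=C(OC)\CC(=O)COc1cc(OC)c(Oc2cc(OC)cc(OC)c2)c(OC)c1 | intermediate
11 | 4-bromo-2-[4-(3,5-dimethoxyphenoxy)-3,5-dimethoxyphenoxy]-5-methoxycyclohex-4-ene-1,3-dione (racemic) | COC1=C(Br)C(=O)C(Oc2cc(OC)c(Oc3cc(OC)cc(OC)c3)c(OC)c2)C(=O)C1 | intermediate
12 | 4-bromo-2-[4-(3,5-dimethoxyphenoxy)-3,5-dimethoxyphenoxy]-5-methoxybenzene-1,3-diol | COc1cc(OC)cc(Oc2c(OC)cc(Oc3c(O)cc(OC)c(Br)c3O)cc2OC)c1 | intermediate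
13 | 2-bromo-4-[4-(3,5-dihydroxyphenoxy)-3,5-dihydroxyphenoxy]benzene-1,3,5-triol | Oc1cc(O)cc(Oc2c(O)cc(Oc3c(O)cc(O)c(Br)c3O)cc2O)c1 | target

Total step count: 7. Longest linear sequence: 5 steps (steps 1, 2, 5, 6, 7; the pyrone branch, steps 3, 4, 5, 6, 7, is equally long).

Steps most likely to fail

Step 6. The opened enolate may return to the pyrone by oxygen acylation faster than carbon closes on the deactivated ester. Methoxide may also cleave the aryloxymethyl ketone by retro-Claisen reaction, or bromine may be lost by halophilic attack of enolates on the keto form of the product. The fallback brings ring C in as an intact arene with the bromine already placed. It sets out from boronate 4, isolated after the borylation of step 2 instead of being oxidised. Purchased 2,4,6-trimethoxyphenol A2 would be brominated with NBS (CH2Cl2, −78 °C) to 3-bromo-2,4,6-trimethoxyphenol F1, whose two free ring positions are equivalent. Chan–Lam coupling of F1 with 4 (Cu(OAc)2, pyridine, B(OH)3, MeCN, air, 60 °C), which leaves an aryl bromide untouched, would give 2-bromo-4-[4-(3,5-dimethoxyphenoxy)-3,5-dimethoxyphenoxy]-1,3,5-trimethoxybenzene F2. BBr3 under the conditions of step 7 would then cleave the seven methyl ethers and come back to the route at 13.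

Step 4. The radical bromination may run on to the dibromomethyl compound, or ionic bromination at C5 may compete. The fallback oxidises the methyl group instead and sets out from 7. A Riley oxidation (SeO2, dioxane, 150 °C, sealed tube) should give 3-bromo-4-methoxy-2-oxo-2H-pyran-6-carbaldehyde F3. NaBH4 (MeOH, 0 °C) should reduce the aldehyde to 3-bromo-6-(hydroxymethyl)-4-methoxy-2H-pyran-2-one F4. A Mitsunobu reaction of F4 with phenol 5 (PPh3, DIAD, THF, 0 °C to rt) would come back to the route at 9.

Step 1. The hindered phenoxide may couple slowly and be consumed by copper-mediated oxidative dimerisation. The fallback transfers the aryl group from hypervalent iodine without a metal and sets out from iodide 2. Oxidation with mCPBA and TsOH·H2O (MeCN, rt), followed by trapping with 1,3,5-trimethoxybenzene, should give (3,5-dimethoxyphenyl)(2,4,6-trimethoxyphenyl)iodonium 4-methylbenzenesulfonate F5. The potassium salt of 1 (t-BuOK, THF, rt) would be arylated by F5 through ligand coupling at iodine, the trimethoxyphenyl group staying on iodine, and the route is rejoined at 3.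

Further compounds
F1 | step 6 | 3-bromo-2,4,6-trimethoxyphenol | COc1cc(OC)c(Br)c(OC)c1O
F2 | step 6 | 2-bromo-4-[4-(3,5-dimethoxyphenoxy)-3,5-dimethoxyphenoxy]-1,3,5-trimethoxybenzene | COc1cc(OC)cc(Oc2c(OC)cc(Oc3c(OC)cc(OC)c(Br)c3OC)cc2OC)c1
F3 | step 4 | 3-bromo-4-methoxy-2-oxo-2H-pyran-6-carbaldehyde | COC1=C(Br)C(=O)OC(C=O)=C1
F4 | step 4 | 3-bromo-6-(hydroxymethyl)-4-methoxy-2H-pyran-2-one | COC1=C(Br)C(=O)OC(CO)=C1
F5 | step 1 | (3,5-dimethoxyphenyl)(2,4,6-trimethoxyphenyl)iodonium 4-methylbenzenesulfonate | COc1cc(OC)cc([I+]c2c(OC)cc(OC)cc2OC)c1.Cc1ccc(S(=O)(=O)[O-])cc1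
A1 | direct plan | 5-bromo-2-(3,5-dimethoxyphenoxy)-1,3-dimethoxybenzene | COc1cc(OC)cc(Oc2c(OC)cc(Br)cc2OC)c1
A2 | direct plan | 2,4,6-trimethoxyphenol | COc1cc(OC)c(O)c(OC)c1
A3 | direct plan | 2-[4-(3,5-dimethoxyphenoxy)-3,5-dimethoxyphenoxy]-1,3,5-trimethoxybenzene | COc1cc(OC)cc(Oc2c(OC)cc(Oc3c(OC)cc(OC)cc3OC)cc2OC)c1
A4 | direct plan | 2-[4-(3,5-dihydroxyphenoxy)-3,5-dihydroxyphenoxy]benzene-1,3,5-triol | Oc1cc(O)cc(Oc2c(O)cc(Oc3c(O)cc(O)cc3O)cc2O)c1
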